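## Retrosynthetic overview

- **Feature:** C5, C8 and C9 all lie on ring B, and C10 is shared with ring A. A C6=C7 alkene plus a C1 ketone (the latent C1=C10 alkene) turns ring B into a cyclohexene whose stereocentres are encoded in alkene geometry.
- **Endgame:** C15 propionate, C15 silyl ether and C18 methyl ester are removed. C1=C10 comes from the 1-ketone by C10 epimerisation, axial alcohol and anti elimination. C6–C7 comes from a diimide reduction.
- **Key disconnection:** C5–C10 and C8–C9 are cut, so rings A and B open (and form) together. This gives a (5E,7E)-diene and a (9E)-enone joined by the tether C1–C4.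
- **Trienone:** Suzuki coupling (C6–C7), Takai olefination (C5=C6) and an enantioselective Michael addition (C3–C4, sets C4). The acceptor is a vinyl dienone built from hexane-2,5-dione by double olefination.

Key step: step 10

**Numbering:** halimane numbering is used. C1–C10 form the decalin, C11–C16 the side chain, C17 sits on C8, C18 (acid) and C19 (methyl) on C4, and C20 on C9. β is the face that carries H-5, H-8, C11 and C18. α is the face that carries C17, C19 and C20.

**Assumption:** the quinidine-derived catalyst of step 7 is taken to give the (S)-centre. If the sense is opposite, its quinine-derived pseudoenantiomer is used. Methyl 2-formylpropanoate is taken as purchasable.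

## Route

**Step 1**
Reactants: 1 hexane-2,5-dione; 2 triethyl phosphonoacetate
Product: 4 diethyl (2E,6E)-3,6-dimethylocta-2,6-dienedioate, via keto enoate 3 (not isolated)
Conditions: NaH, THF, 0 °C to reflux; E,Z and Z,Z isomers removed by chromatography
Reagents that add atoms: triethyl phosphonoacetate (2), CCOC(=O)CP(=O)(OCC)OCC
Why: Double Horner–Wadsworth–Emmons olefination of the two methyl ketones, in which the stabilised phosphonate anion favours the E-enoate at each end, and purification here fixes the later C9=C10 and C13=C14 geometries.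

**Step 2**
Reactants: 4 diethyl (2E,6E)-3,6-dimethylocta-2,6-dienedioate
Product: 5 (2E,6E)-3,6-dimethylocta-2,6-diene-1,8-diol
Conditions: i-Bu2AlH, CH2Cl2, −78 to 0 °C; aq. potassium sodium tartrate
Reagents that add atoms: none
Why: i-Bu2AlH reduces α,β-unsaturated esters in the 1,2-sense to allylic alcohols without touching or isomerising the trisubstituted alkenes.

**Step 3**
Reactants: 5 (2E,6E)-3,6-dimethylocta-2,6-diene-1,8-diol; 6 tert-butyldiphenylsilyl chloride
Product: 7 (2E,6E)-8-(tert-butyldiphenylsilyloxy)-3,6-dimethylocta-2,6-dien-1-ol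
Conditions: NaH (1 equiv), THF, rt; then t-BuPh2SiCl (1 equiv)
Reagents that add atoms: tert-butyldiphenylsilyl chloride (6), CC(C)(C)[Si](Cl)(c1ccccc1)c1ccccc1
Why: Monosilylation of a symmetrical diol through its monosodium alkoxide, where the two ends are equivalent so that no regiochemical question arises, and the diphenyl-tert-butylsilyl ether is chosen because this allylic ether must later survive excess Me2AlCl.

**Step 4**
Reactants: 7 (2E,6E)-8-(tert-butyldiphenylsilyloxy)-3,6-dimethylocta-2,6-dien-1-ol
Product: 8 (2E,6E)-8-(tert-butyldiphenylsilyloxy)-3,6-dimethylocta-2,6-dienal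
Conditions: activated MnO2, CH2Cl2, rt
Reagents that add atoms: none
Why: MnO2 oxidation of an allylic alcohol, which stops at the enal and keeps the E geometry.

**Step 5**
Reactants: 8 (2E,6E)-8-(tert-butyldiphenylsilyloxy)-3,6-dimethylocta-2,6-dienal; 9 vinylmagnesium bromide
Product: 10 (4E,8E)-10-(tert-butyldiphenylsilyloxy)-5,8-dimethyldeca-1,4,8-trien-3-ol (racemic carbinol)
Conditions: THF, −78 to 0 °C; aqueous work-up
Reagents that add atoms: vinylmagnesium bromide (9), C=C[Mg]Br
Why: 1,2-Grignard addition to a β,β-disubstituted enal, whose carbinol centre is of no consequence because it is oxidised in the next step.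

**Step 6**
Reactants: 10 (4E,8E)-10-(tert-butyldiphenylsilyloxy)-5,8-dimethyldeca-1,4,8-trien-3-ol
Product: 11 (4E,8E)-10-(tert-butyldiphenylsilyloxy)-5,8-dimethyldeca-1,4,8-trien-3-one
Conditions: activated MnO2, CH2Cl2, rt; used without storage
Reagents that add atoms: none
Why: The vinyl addition delivers a carbinol, so a second MnO2 oxidation of this doubly allylic alcohol is needed to reach the cross-conjugated vinyl dienone.

**Step 7**
Reactants: 11 (4E,8E)-10-(tert-butyldiphenylsilyloxy)-5,8-dimethyldeca-1,4,8-trien-3-one; 12 methyl 2-formylpropanoate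
Product: 13 methyl (2S,6E,10E)-12-(tert-butyldiphenylsilyloxy)-2-formyl-2,7,10-trimethyl-5-oxododeca-6,10-dienoate
Conditions: 9-O-(phenanthren-9-yl)cupreidine, C33H30N2O2 (10 mol %), CH2Cl2, −25 °C
Reagents that add atoms: methyl 2-formylpropanoate (12), COC(=O)C(C)C=O
Why: Enantioselective Michael addition of a 2-substituted 1,3-dicarbonyl donor to a vinyl ketone under bifunctional cinchona catalysis, in which the quinuclidine nitrogen deprotonates the largely enolised formyl ester, the 6'-OH group binds the enone, only the unsubstituted vinyl terminus of 11 is attacked, and the chiral ion pair sets the quaternary centre C4 as S in a product with no acidic C–H left for racemisation.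

**Step 8**
Reactants: 13 methyl (2S,6E,10E)-12-(tert-butyldiphenylsilyloxy)-2-formyl-2,7,10-trimethyl-5-oxododeca-6,10-dienoate; 14 iodoform
Product: 15 methyl (2S,6E,10E)-12-(tert-butyldiphenylsilyloxy)-2-[(E)-2-iodoethenyl]-2,7,10-trimethyl-5-oxododeca-6,10-dienoate
Conditions: CrCl2 (6 equiv), CHI3 (2 equiv), THF–dioxane, 0 °C to rt
Reagents that add atoms: iodoform (14), IC(I)I
Why: Takai olefination, whose geminal dichromium reagent adds to aldehydes only, leaves ketone, enone, ester and silyl ether alone, gives the E-iodoalkene with a bulky α-quaternary aldehyde, and is non-basic, so that the retro-Michael cleavage which a phosphorus ylide could trigger in 13 is avoided.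

**Step 9**
Reactants: 15 methyl (2S,6E,10E)-12-(tert-butyldiphenylsilyloxy)-2-[(E)-2-iodoethenyl]-2,7,10-trimethyl-5-oxododeca-6,10-dienoate; 16 (E)-prop-1-enylboronic acid
Product: 17 methyl (2S,6E,10E)-12-(tert-butyldiphenylsilyloxy)-2,7,10-trimethyl-5-oxo-2-[(1E,3E)-penta-1,3-dienyl]dodeca-6,10-dienoate
Conditions: Pd(PPh3)4 (5 mol %), Cs2CO3, THF–H2O, rt to 40 °C
Reagents that add atoms: (E)-prop-1-enylboronic acid (16), C/C=C/B(O)O
Why: Suzuki–Miyaura coupling, which proceeds with retention at both sp2 carbons, so that the (5E,7E)-diene on which C5 and C8 depend is obtained in one geometry.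

**Step 10**
Reactants: 17 methyl (2S,6E,10E)-12-(tert-butyldiphenylsilyloxy)-2,7,10-trimethyl-5-oxo-2-[(1E,3E)-penta-1,3-dienyl]dodeca-6,10-dienoate
Product: 18 methyl (4S,5S,8R,9S,10S)-15-(tert-butyldiphenylsilyloxy)-1-oxohalima-6,13E-dien-18-oate (cis-fused; H-5 and H-10 both β)
Conditions: Me2AlCl (2.5 equiv), CH2Cl2 (0.01 M), −78 to 0 °C; cold dilute HCl quench
Reagents that add atoms: none
Why: This is a concerted, asynchronous, suprafacial [4+2] addition of the (5E,7E)-diene to the aluminium-complexed s-cis (E)-enone, that is, the known Lewis-acid-promoted intramolecular Diels–Alder reaction of deca-1,7,9-trien-3-ones. Ring B (C5–C6–C7–C8–C9–C10) closes as the new cyclohexene through C8–C9 (leading, at the enone β-carbon) and C5–C10, and ring A (C1–C2–C3–C4–C5–C10) closes in the same event because the four-atom tether C1–C4 spans the C5–C10 bond. The E,E-diene puts C4 and C17 on one face of ring B, the E-enone keeps C20 cis to C1 and C11 cis to H-10, and the transition state with the complexed C1 carbonyl and the small C20 methyl under the diene links the two pairs, so that C17 and C20 share the α face while H-5, H-8, H-10 and C11 share the β face. The absolute sense comes from C4: as with other 6-substituted decatrienones, the early transition state should keep the allylic carbon in its eclipsed rotamer, with C3 on the reacting face, the small C19 methyl eclipsing C5=C6 and the aluminium-complexed ester pointing outwards beside H-5, which places C18 cis to H-5. The step needs endo over exo selectivity, secured by the Lewis acid on the tether carbonyl, and diene-face selectivity, secured only by the size gap between methyl and complexed ester (hence more than two equivalents of Me2AlCl), so this second bias should be modest and the C4/C5 diastereomers are separated here. C10 is a transient centre that disappears in step 14.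

**Step 11**
Reactants: 18 methyl (4S,5S,8R,9S,10S)-15-(tert-butyldiphenylsilyloxy)-1-oxohalima-6,13E-dien-18-oate
Product: 19 methyl (4S,5S,8R,9S,10S)-15-(tert-butyldiphenylsilyloxy)-1-oxohalim-13E-en-18-oate (cis-fused)
Conditions: KO2CN=NCO2K (excess), AcOH, MeOH, 0 °C to rt
Reagents that add atoms: none
Why: Diimide reduction by concerted syn transfer of two hydrogens, in which the cis-disubstituted C6=C7 alkene reacts far faster than the trisubstituted C13=C14 alkene, carbonyl groups and the allylic C–O bond are inert, and the azodicarboxylate source avoids the hydrazone formation that a sulfonyl hydrazide could cause at C1.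

**Step 12**
Reactants: 19 methyl (4S,5S,8R,9S,10S)-15-(tert-butyldiphenylsilyloxy)-1-oxohalim-13E-en-18-oate
Product: 20 methyl (4S,5S,8R,9S,10R)-15-(tert-butyldiphenylsilyloxy)-1-oxohalim-13E-en-18-oate (trans-fused; H-10 α)
Conditions: NaOMe (0.2 equiv), MeOH–THF, 50 °C
Reagents that add atoms: none
Why: Base-catalysed epimerisation through the C1–C10 enolate, driven by the fact that either chair–chair form of the cis-fused ketone holds a syn-diaxial carbon pair (C1/C17 or C4/C20) whereas the trans-fused ketone has C11 and C17 axial only against hydrogens, with methoxide degenerate towards the methyl ester and C4, C5, C8 and C9 not enolisable.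

**Step 13**
Reactants: 20 methyl (4S,5S,8R,9S,10R)-15-(tert-butyldiphenylsilyloxy)-1-oxohalim-13E-en-18-oate
Product: 21 methyl (1R,4S,5S,8R,9S,10R)-15-(tert-butyldiphenylsilyloxy)-1-hydroxyhalim-13E-en-18-oate (1β-OH, axial)
Conditions: LiBH(s-Bu)3, THF, −78 to 0 °C; then NaOH, H2O2
Reagents that add atoms: none
Why: Bulky-hydride reduction by equatorial attack from the α face, opposite the axial C11 chain on C9 (the situation of a steroidal 11-ketone giving the 11β-alcohol), which sets C1 as the axial alcohol anti-periplanar to H-10 while the hindered neopentyl-type ester is left untouched.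

**Step 14**
Reactants: 21 methyl (1R,4S,5S,8R,9S,10R)-15-(tert-butyldiphenylsilyloxy)-1-hydroxyhalim-13E-en-18-oate
Product: 23 methyl (4S,5S,8R,9S)-15-(tert-butyldiphenylsilyloxy)halima-1(10),13E-dien-18-oate, via chlorosulfite 22 (not isolated)
Conditions: SOCl2, pyridine, 0 °C
Reagents that add atoms: none
Why: Pyridine-mediated E2 dehydration of the chlorosulfite, in which the axial leaving group is anti-periplanar to the tertiary axial H-10, Zaitsev orientation and release of the syn-axial O/C11 compression favour the trisubstituted C1=C10 alkene (as in 11β-hydroxy steroid to 9(11)-ene), and the buffered medium prevents migration of the alkene.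

**Step 15**
Reactants: 23 methyl (4S,5S,8R,9S)-15-(tert-butyldiphenylsilyloxy)halima-1(10),13E-dien-18-oate
Product: 24 (4S,5S,8R,9S)-15-(tert-butyldiphenylsilyloxy)halima-1(10),13E-dien-18-oic acid
Conditions: EtSNa, DMF, 90 °C; then dilute HCl
Reagents that add atoms: none
Why: SN2 dealkylation of a hindered methyl ester, in which the thiolate attacks the O-methyl carbon and not the shielded C18 carbonyl, done before the base-labile propionate is present.

**Step 16**
Reactants: 24 (4S,5S,8R,9S)-15-(tert-butyldiphenylsilyloxy)halima-1(10),13E-dien-18-oic acid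
Product: 25 (4S,5S,8R,9S)-15-hydroxyhalima-1(10),13E-dien-18-oic acid
Conditions: Bu4NF (3 equiv), THF, rt; then dilute HCl to pH 4
Reagents that add atoms: none
Why: Fluoride-induced cleavage of the silyl ether, driven by the Si–F bond and indifferent to the carboxylate and both alkenes.

**Step 17**
Reactants: 25 (4S,5S,8R,9S)-15-hydroxyhalima-1(10),13E-dien-18-oic acid; 26 propionic anhydride
Product: 27 (4S,5S,8R,9S)-15-propanoyloxyhalima-1(10),13E-dien-18-oic acid (CNP0223570.1)
Conditions: (EtCO)2O, pyridine, DMAP (cat.), CH2Cl2, 0 °C to rt; aqueous work-up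
Reagents that add atoms: propionic anhydride (26), CCC(=O)OC(=O)CC
Why: DMAP-catalysed acylation of the unhindered primary allylic alcohol, while the tertiary C18 acid is too hindered to be acylated lastingly and any mixed anhydride is hydrolysed on work-up.

## Compound list

1 | hexane-2,5-dione | CC(=O)CCC(C)=O | starting material
2 | triethyl phosphonoacetate | CCOC(=O)CP(=O)(OCC)OCC | starting material
3 | ethyl (E)-3-methyl-6-oxohept-2-enoate | CCOC(=O)/C=C(\C)CCC(C)=O | intermediate
4 | diethyl (2E,6E)-3,6-dimethylocta-2,6-dienedioate | CCOC(=O)/C=C(\C)CC/C(C)=C/C(=O)OCC | intermediate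
5 | (2E,6E)-3,6-dimethylocta-2,6-diene-1,8-diol | OC/C=C(\C)CC/C(C)=C/CO | intermediate
6 | tert-butyldiphenylsilyl chloride | CC(C)(C)[Si](Cl)(c1ccccc1)c1ccccc1 | starting material
7 | (2E,6E)-8-(tert-butyldiphenylsilyloxy)-3,6-dimethylocta-2,6-dien-1-ol | OC/C=C(\C)CC/C(C)=C/CO[Si](c1ccccc1)(c1ccccc1)C(C)(C)C | intermediate
8 | (2E,6E)-8-(tert-butyldiphenylsilyloxy)-3,6-dimethylocta-2,6-dienal | O=C/C=C(\C)CC/C(C)=C/CO[Si](c1ccccc1)(c1ccccc1)C(C)(C)C | intermediate
9 | vinylmagnesium bromide | C=C[Mg]Br | starting material
10 | (4E,8E)-10-(tert-butyldiphenylsilyloxy)-5,8-dimethyldeca-1,4,8-trien-3-ol (racemic) | C=CC(O)/C=C(\C)CC/C(C)=C/CO[Si](c1ccccc1)(c1ccccc1)C(C)(C)C | intermediate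
11 | (4E,8E)-10-(tert-butyldiphenylsilyloxy)-5,8-dimethyldeca-1,4,8-trien-3-one | C=CC(=O)/C=C(\C)CC/C(C)=C/CO[Si](c1ccccc1)(c1ccccc1)C(C)(C)C | intermediate
12 | methyl 2-formylpropanoate | COC(=O)C(C)C=O | starting material
13 | methyl (2S,6E,10E)-12-(tert-butyldiphenylsilyloxy)-2-formyl-2,7,10-trimethyl-5-oxododeca-6,10-dienoate | O=C[C@@](C)(C(=O)OC)CCC(=O)/C=C(\C)CC/C(C)=C/CO[Si](c1ccccc1)(c1ccccc1)C(C)(C)C | intermediate
14 | iodoform | IC(I)I | starting material
15 | methyl (2S,6E,10E)-12-(tert-butyldiphenylsilyloxy)-2-[(E)-2-iodoethenyl]-2,7,10-trimethyl-5-oxododeca-6,10-dienoate | I/C=C/[C@@](C)(C(=O)OC)CCC(=O)/C=C(\C)CC/C(C)=C/CO[Si](c1ccccc1)(c1ccccc1)C(C)(C)C | intermediate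
16 | (E)-prop-1-enylboronic acid | C/C=C/B(O)O | starting material
17 | methyl (2S,6E,10E)-12-(tert-butyldiphenylsilyloxy)-2,7,10-trimethyl-5-oxo-2-[(1E,3E)-penta-1,3-dienyl]dodeca-6,10-dienoate | C/C=C/C=C/[C@@](C)(C(=O)OC)CCC(=O)/C=C(\C)CC/C(C)=C/CO[Si](c1ccccc1)(c1ccccc1)C(C)(C)C | intermediate
18 | methyl (4S,5S,8R,9S,10S)-15-(tert-butyldiphenylsilyloxy)-1-oxohalima-6,13E-dien-18-oate (cis-fused) | CC(C)(C)[Si](c1ccccc1)(c1ccccc1)OC/C=C(\C)CC[C@]1(C)[C@H]2C(=O)CC[C@](C)(C(=O)OC)[C@H]2C=C[C@H]1C | intermediate
19 | methyl (4S,5S,8R,9S,10S)-15-(tert-butyldiphenylsilyloxy)-1-oxohalim-13E-en-18-oate (cis-fused) | CC(C)(C)[Si](c1ccccc1)(c1ccccc1)OC/C=C(\C)CC[C@]1(C)[C@H]2C(=O)CC[C@](C)(C(=O)OC)[C@H]2CC[C@H]1C | intermediate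
20 | methyl (4S,5S,8R,9S,10R)-15-(tert-butyldiphenylsilyloxy)-1-oxohalim-13E-en-18-oate (trans-fused) | CC(C)(C)[Si](c1ccccc1)(c1ccccc1)OC/C=C(\C)CC[C@]1(C)[C@@H]2C(=O)CC[C@](C)(C(=O)OC)[C@H]2CC[C@H]1C | intermediate
21 | methyl (1R,4S,5S,8R,9S,10R)-15-(tert-butyldiphenylsilyloxy)-1-hydroxyhalim-13E-en-18-oate | CC(C)(C)[Si](c1ccccc1)(c1ccccc1)OC/C=C(\C)CC[C@]1(C)[C@@H]2[C@H](O)CC[C@](C)(C(=O)OC)[C@H]2CC[C@H]1C | intermediate
22 | 1β-chlorosulfite of 21 | CC(C)(C)[Si](c1ccccc1)(c1ccccc1)OC/C=C(\C)CC[C@]1(C)[C@@H]2[C@H](OS(=O)Cl)CC[C@](C)(C(=O)OC)[C@H]2CC[C@H]1C | intermediate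
23 | methyl (4S,5S,8R,9S)-15-(tert-butyldiphenylsilyloxy)halima-1(10),13E-dien-18-oate | CC(C)(C)[Si](c1ccccc1)(c1ccccc1)OC/C=C(\C)CC[C@]1(C)C2=CCC[C@](C)(C(=O)OC)[C@H]2CC[C@H]1C | intermediate
24 | (4S,5S,8R,9S)-15-(tert-butyldiphenylsilyloxy)halima-1(10),13E-dien-18-oic acid | CC(C)(C)[Si](c1ccccc1)(c1ccccc1)OC/C=C(\C)CC[C@]1(C)C2=CCC[C@](C)(C(=O)O)[C@H]2CC[C@H]1C | intermediate
25 | (4S,5S,8R,9S)-15-hydroxyhalima-1(10),13E-dien-18-oic acid | OC/C=C(\C)CC[C@]1(C)C2=CCC[C@](C)(C(=O)O)[C@H]2CC[C@H]1C | intermediate
26 | propionic anhydride | CCC(=O)OC(=O)CC | starting material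
27 | (4S,5S,8R,9S)-15-propanoyloxyhalima-1(10),13E-dien-18-oic acid (CNP0223570.1) | CCC(=O)OC/C=C(\C)CC[C@]1(C)C2=CCC[C@](C)(C(=O)O)[C@H]2CC[C@H]1C | target

## Step count and risks

Total step count: 17. Longest linear sequence: 17 steps (1 to 27).

**Step 10.**
- What may go wrong: the fully β-substituted enone may add slowly. Warming may erode the endo preference or allow rotation about the complexed C9=C10 bond. C4 may discriminate only weakly between the two diene faces.
- Fallback, from 17 and back at 18: the ketone is turned into a cationic and much stronger dienophile.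
- Treatment of 17 with 1,2-bis(trimethylsilyloxy)ethane and catalytic Me3SiOTf in CH2Cl2 at −78 °C should give the ethylene ketal of the trienone F1 without moving the C9=C10 alkene.
- The same silyl triflate reopens the dioxolane to a 2-alkenyl-1,3-dioxolan-2-ylium ion. This should add to the diene well below 0 °C (ionic Diels–Alder reaction), where small energy differences between the competing transition states count for more, and then reclose to the ethylene ketal of the cis-fused cycloadduct F2.
- Hydrolysis with pyridinium tosylate in wet acetone returns 18.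

**Step 7.**
- What may go wrong: the catalyst may differentiate formyl and ester groups poorly in the ion pair, or an uncatalysed background addition may lower the enantiomeric purity of C4, the only source of absolute configuration.
- Fallback, from 12 and 11 and back at 13: a stoichiometric chiral amine replaces the catalyst.
- Condensation of 12 with (S)-1-phenylethylamine should give the hydrogen-bonded (Z)-enamino ester F3.
- Its deracemising Michael addition to 11 (THF, rt to 40 °C) passes through a compact aza-ene-like transition state on the face anti to the phenyl group and should give the (S)-configured imine adduct F4.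
- Aqueous acetic acid hydrolyses F4 to 13.

**Step 14 (together with step 13).**
- What may go wrong: elimination may run towards C2, chloride may substitute at C1, or the reduction may give the equatorial alcohol, which lacks the anti-periplanar arrangement.
- Fallback, from 20 and back at 23: the alcohol is bypassed by carbene chemistry.
- Ketone 20 is condensed with tosylhydrazine to the tosylhydrazone F5.
- Its sodium salt (NaH, diglyme, 150 °C, aprotic Bamford–Stevens reaction) loses nitrogen and sulfinate.
- The C1 carbene should then take the tertiary H-10 in a 1,2-shift to give the more substituted alkene 23.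

## Further compounds

F1 | step 10 | ethylene ketal of trienone 17 | C/C=C/C=C/[C@@](C)(C(=O)OC)CCC1(OCCO1)/C=C(\C)CC/C(C)=C/CO[Si](c1ccccc1)(c1ccccc1)C(C)(C)C
F2 | step 10 | ethylene ketal of cis-fused cycloadduct 18 | CC(C)(C)[Si](c1ccccc1)(c1ccccc1)OC/C=C(\C)CC[C@]1(C)[C@H]2C3(OCCO3)CC[C@](C)(C(=O)OC)[C@H]2C=C[C@H]1C
F3 | step 7 | methyl (Z)-2-methyl-3-{[(1S)-1-phenylethyl]amino}prop-2-enoate | COC(=O)/C(C)=C\N[C@@H](C)c1ccccc1
F4 | step 7 | (1S)-1-phenylethyl imine of keto aldehyde 13 | C[C@H](/N=C/[C@@](C)(C(=O)OC)CCC(=O)/C=C(\C)CC/C(C)=C/CO[Si](c1ccccc1)(c1ccccc1)C(C)(C)C)c1ccccc1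
F5 | step 14 | tosylhydrazone of ketone 20 | CC(C)(C)[Si](c1ccccc1)(c1ccccc1)OC/C=C(\C)CC[C@]1(C)[C@@H]2C(=NNS(=O)(=O)c3ccc(C)cc3)CC[C@](C)(C(=O)OC)[C@H]2CC[C@H]1C
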